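**Retrosynthetic overview**
1. Wittig disconnections at C11=C12 and C11'=C12' (carotenoid numbering) give cyclic C20 phosphonium salt 18, C10 dialdehyde 34 and acyclic C20 phosphonium salt 33.
2. In 18, the C6–C7 bond comes from a trans-selective copper-catalysed conjugate alkenylation of enone 7 with dienyl unit 11; enol triflate reduction then fixes the C4=C5 alkene.
3. In 7, the C2 stereocentre and its C–C bond come from a new IDPi/silylium-catalysed enantioselective conjugate allylation of dienone 2; cross-metathesis finishes the side chain.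
4. In 33, C2' comes from Sharpless epoxidation of prenol and C2-selective allyl opening, followed by two vinylogous Horner–Wadsworth–Emmons extensions.
5. Ring order: the only ring is not formed in the route; it is carried through from cyclohexenone 1.

Assumption: 1, 8, 19, 25 and 34 are taken as catalogue chemicals, and the target SMILES is read as the all-E (2S,6R,2'R) isomer with the C2 and C6 ring substituents trans.

**Route**

Step 1
Reactants: 1 2,4,4-trimethylcyclohex-2-en-1-one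
Product: 2 2,4,4-trimethylcyclohexa-2,5-dien-1-one
Conditions: DDQ (1.3 equiv), 1,4-dioxane, reflux
Reagents that add atoms: none
Why: DDQ dehydrogenation of the enone at its only free α'/β' pair (C6/C5) gives the cross-conjugated dienone, as in the classical dehydrogenation of 4,4-disubstituted cyclohexenones.

Step 2
Reactants: 2 2,4,4-trimethylcyclohexa-2,5-dien-1-one
Product: 4 (5R)-2,4,4-trimethyl-5-(prop-2-en-1-yl)cyclohex-2-en-1-one, via silyl dienol ether 3 (not isolated)
Conditions: allylSiMe3 (2.5 equiv), IDPi acid HN[P(=NSO2CF3)(O2C20H10Ar2)]2 (Ar = 3,5-(CF3)2C6H3, both binaphthyl units S) (3 mol%), toluene, −60 °C; then aq. HCl (1 mol/L), THF, 0 °C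
Reagents that add atoms: allyltrimethylsilane C=CC[Si](C)(C)C
Why: Proposed new method: the acid and allylSiMe3 generate a silylium ion paired with the confined chiral IDPi anion, which O-silylates the dienone to a silyloxycyclohexadienyl cation held in the chiral pocket; allylSiMe3 attacks the less hindered β-carbon C5 (C3 is flanked by the C2 methyl and the gem-dimethyl group) on one enantiotopic face, the β-silyl cation passes Me3Si+ to the next dienone, the product rests as dienol ether 3 (protected from a second allylation) and acid work-up gives (5R)-4, the catalyst antipode being chosen to give R; the closest known reactions are the racemic TiCl4-mediated Hosomi–Sakurai conjugate allylation of enones and IDPi/silylium-catalysed asymmetric Hosomi–Sakurai allylation of aldehydes and Mukaiyama–Michael additions.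

Step 3
Reactants: 4 (5R)-2,4,4-trimethyl-5-(prop-2-en-1-yl)cyclohex-2-en-1-one
Product: 5 (2E)-2-methyl-4-[(1R)-2,2,4-trimethyl-5-oxocyclohex-3-en-1-yl]but-2-enal
Conditions: methacrolein (8 equiv), second-generation Hoveyda–Grubbs catalyst RuCl2(=CH-C6H4-2-OiPr)(1,3-dimesitylimidazolidin-2-ylidene) (5 mol%), CH2Cl2, 40 °C
Reagents that add atoms: methacrolein CC(=C)C=O
Why: Olefin cross-metathesis of the terminal allyl group with methacrolein gives the thermodynamically favoured (E)-trisubstituted enal, while the electron-poor trisubstituted ring alkene is inert and the stereocentre is untouched.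

Step 4
Reactants: 5 (2E)-2-methyl-4-[(1R)-2,2,4-trimethyl-5-oxocyclohex-3-en-1-yl]but-2-enal
Product: 6 (5R)-5-[(2E)-4-hydroxy-3-methylbut-2-en-1-yl]-2,4,4-trimethylcyclohex-2-en-1-one
Conditions: NaBH4 (0.35 equiv), MeOH/CH2Cl2 (1:1), −78 °C
Reagents that add atoms: none
Why: Chemoselective borohydride 1,2-reduction, since the unhindered aldehyde is reduced far faster at −78 °C than the hindered α-methyl enone ketone.

Step 5
Reactants: 6 (5R)-5-[(2E)-4-hydroxy-3-methylbut-2-en-1-yl]-2,4,4-trimethylcyclohex-2-en-1-one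
Product: 7 (5R)-5-[(2E)-4-{[tert-butyl(diphenyl)silyl]oxy}-3-methylbut-2-en-1-yl]-2,4,4-trimethylcyclohex-2-en-1-one
Conditions: t-BuPh2SiCl, imidazole, DMF, 0 °C to rt
Reagents that add atoms: tert-butyl(chloro)diphenylsilane CC(C)(C)[Si](Cl)(c1ccccc1)c1ccccc1
Why: Standard silylation of the primary allylic alcohol gives a TBDPS ether that survives the organometallic, acidic and basic steps up to the final deprotection.

Step 6
Reactants: 8 (2E)-3-methylpent-2-en-4-yn-1-ol
Product: 9 tert-butyl(dimethyl){[(2E)-3-methylpent-2-en-4-yn-1-yl]oxy}silane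
Conditions: t-BuMe2SiCl, imidazole, DMF, rt
Reagents that add atoms: tert-butyl(chloro)dimethylsilane CC(C)(C)[Si](C)(C)Cl
Why: Routine silyl protection of the primary alcohol before the organometallic steps.

Step 7
Reactants: 9 tert-butyl(dimethyl){[(2E)-3-methylpent-2-en-4-yn-1-yl]oxy}silane
Product: 11 tert-butyl{[(2E,4E)-5-iodo-3-methylpenta-2,4-dien-1-yl]oxy}dimethylsilane, via alkenylzirconocene 10 (not isolated)
Conditions: Cp2Zr(H)Cl, THF, rt; then I2, 0 °C
Reagents that add atoms: zirconocene chloride hydride [H][Zr](Cl)(C1C=CC=C1)C1C=CC=C1 (Zr fragment only in 10); iodine II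
Why: Hydrozirconation of the terminal alkyne (syn addition, Zr on the terminal carbon) followed by iodinolysis with retention gives the (E)-vinyl iodide and leaves the trisubstituted alkene alone.

Step 8
Reactants: 7 TBDPS-protected enone; 11 dienyl iodide
Product: 13 {[(3S,5R)-3-[(1E,3E)-5-{[tert-butyl(dimethyl)silyl]oxy}-3-methylpenta-1,3-dien-1-yl]-5-[(2E)-4-{[tert-butyl(diphenyl)silyl]oxy}-3-methylbut-2-en-1-yl]-2,4,4-trimethylcyclohex-1-en-1-yl]oxy}trimethylsilane, via dienylmagnesium chloride 12 (not isolated)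
Conditions: 11, i-PrMgCl·LiCl, THF, −20 to 0 °C; then CuBr·SMe2 (10 mol%), 7, Me3SiCl, HMPA, THF, −78 to −40 °C; Et3N quench
Reagents that add atoms: isopropylmagnesium chloride–lithium chloride CC(C)[Mg]Cl.[Li+].[Cl-] (MgCl of 12); chlorotrimethylsilane C[Si](C)(C)Cl
Why: Copper-catalysed, chlorosilane-accelerated conjugate addition of the alkenyl Grignard reagent (Kuwajima–Nakamura conditions) proceeds by axial attack on the enone β-carbon anti to the pseudo-equatorial side chain across the gem-dimethyl carbon, which sets the new centre trans (3S by priority), and the enolate is trapped regiospecifically as the silyl enol ether.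

Step 9
Reactants: 13 trimethylsilyl enol ether
Product: 15 (3S,5R)-3-[(1E,3E)-5-{[tert-butyl(dimethyl)silyl]oxy}-3-methylpenta-1,3-dien-1-yl]-5-[(2E)-4-{[tert-butyl(diphenyl)silyl]oxy}-3-methylbut-2-en-1-yl]-2,4,4-trimethylcyclohex-1-en-1-yl trifluoromethanesulfonate, via lithium enolate 14 (not isolated)
Conditions: MeLi, THF, 0 °C; then N-(5-chloropyridin-2-yl)bis(trifluoromethanesulfonyl)imide, −78 to 0 °C
Reagents that add atoms: methyllithium [Li]C (Li of 14); N-(5-chloropyridin-2-yl)-1,1,1-trifluoro-N-(trifluoromethanesulfonyl)methanesulfonamide FC(F)(F)S(=O)(=O)N(c1ccc(Cl)cn1)S(=O)(=O)C(F)(F)F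
Why: Methyllithium cleavage of the silyl enol ether releases the regiodefined tetrasubstituted lithium enolate, which is O-triflated (Comins triflation) without touching either stereocentre.

Step 10
Reactants: 15 enol triflate
Product: 16 tert-butyl{[(2E,4E)-5-[(1R,5S)-5-[(2E)-4-{[tert-butyl(diphenyl)silyl]oxy}-3-methylbut-2-en-1-yl]-2,6,6-trimethylcyclohex-2-en-1-yl]-3-methylpenta-2,4-dien-1-yl]oxy}dimethylsilane
Conditions: Pd(OAc)2 (5 mol%), PPh3 (10 mol%), HCO2H, n-Bu3N, DMF, 60 °C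
Reagents that add atoms: none
Why: Palladium-catalysed formate reduction of the enol triflate (oxidative addition to zerovalent palladium, formate decarboxylation, reductive elimination) replaces OTf by H with the double bond locked at C4=C5, so it cannot drift into conjugation; the descriptors become 1R,5S by priority only.

Step 11
Reactants: 16 bis-silyl ether
Product: 17 (2E,4E)-5-[(1R,5S)-5-[(2E)-4-{[tert-butyl(diphenyl)silyl]oxy}-3-methylbut-2-en-1-yl]-2,6,6-trimethylcyclohex-2-en-1-yl]-3-methylpenta-2,4-dien-1-ol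
Conditions: PPTS (10 mol%), MeOH/CH2Cl2, rt
Reagents that add atoms: none
Why: Mild acid-catalysed methanolysis removes the primary TBS ether selectively because the TBDPS ether is roughly two orders of magnitude more stable to acid.

Step 12
Reactants: 17 dienyl alcohol
Product: 18 {(2E,4E)-5-[(1R,5S)-5-[(2E)-4-{[tert-butyl(diphenyl)silyl]oxy}-3-methylbut-2-en-1-yl]-2,6,6-trimethylcyclohex-2-en-1-yl]-3-methylpenta-2,4-dien-1-yl}(triphenyl)phosphonium bromide
Conditions: PPh3·HBr (1.05 equiv), CH2Cl2/MeOH, 0 °C to rt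
Reagents that add atoms: triphenylphosphine hydrobromide [Br-].c1ccc(cc1)[PH+](c1ccccc1)c1ccccc1
Why: Acid-promoted ionisation of the dienylic alcohol and capture of the pentadienyl cation at its unhindered primary terminus by PPh3 is the standard Wittig-salt formation of ionylidene chemistry, which is known to preserve the C6 configuration of ε-type rings.

Step 13
Reactants: 19 3-methylbut-2-en-1-ol
Product: 20 [(2S)-3,3-dimethyloxiran-2-yl]methanol
Conditions: Ti(OiPr)4 (10 mol%), L-(+)-diethyl tartrate (12 mol%), t-BuOOH, 4 Å molecular sieves, CH2Cl2, −20 °C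
Reagents that add atoms: tert-butyl hydroperoxide CC(C)(C)OO
Why: Sharpless asymmetric epoxidation, in which the titanium L-(+)-tartrate catalyst delivers oxygen to one enantioface of the allylic alcohol and sets the (2S) centre in the same sense as with geraniol.

Step 14
Reactants: 20 [(2S)-3,3-dimethyloxiran-2-yl]methanol
Product: 21 (2R)-3-methyl-2-(prop-2-en-1-yl)butane-1,3-diol
Conditions: allylMgCl (3 equiv), CuI (10 mol%), THF, −30 to 0 °C
Reagents that add atoms: allylmagnesium chloride C=CC[Mg]Cl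
Why: Copper-catalysed SN2 opening of the 2,3-epoxy alcohol can only occur at C2 because C3 is fully substituted, and inversion there turns the (2S)-epoxide into the (2R)-1,3-diol that carries the future C2' centre.

Step 15
Reactants: 21 (2R)-3-methyl-2-(prop-2-en-1-yl)butane-1,3-diol
Product: 22 (2R)-3-methyl-2-(3-methylbut-2-en-1-yl)butane-1,3-diol
Conditions: 2-methylbut-2-ene (20 equiv), second-generation Grubbs catalyst RuCl2(=CHPh)(PCy3)(1,3-dimesitylimidazolidin-2-ylidene) (3 mol%), CH2Cl2, 40 °C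
Reagents that add atoms: 2-methylbut-2-ene CC=C(C)C
Why: Olefin cross-metathesis with 2-methylbut-2-ene converts the terminal allyl group into a prenyl group and tolerates the free hydroxyls.

Step 16
Reactants: 22 (2R)-3-methyl-2-(3-methylbut-2-en-1-yl)butane-1,3-diol
Product: 23 (2S)-2-(2-hydroxypropan-2-yl)-5-methylhex-4-enal
Conditions: TEMPO (10 mol%), PhI(OAc)2 (1.1 equiv), CH2Cl2, rt
Reagents that add atoms: none
Why: TEMPO/PhI(OAc)2 oxidation is selective for the primary alcohol and its near-neutral medium avoids retro-aldol cleavage and epimerisation, the descriptor changing to S by priority only.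

Step 17
Reactants: 23 (2S)-2-(2-hydroxypropan-2-yl)-5-methylhex-4-enal
Product: 24 (2S)-5-methyl-2-{2-[(triethylsilyl)oxy]propan-2-yl}hex-4-enal
Conditions: Et3SiOTf, 2,6-lutidine, CH2Cl2, −78 °C
Reagents that add atoms: triethylsilyl trifluoromethanesulfonate CC[Si](CC)(CC)OS(=O)(=O)C(F)(F)F
Why: Silyl triflate/lutidine silylation caps the hindered tertiary alcohol at low temperature, which blocks retro-aldol cleavage in the basic olefination that follows.

Step 18
Reactants: 24 silyl-protected aldehyde; 25 ethyl (2E)-4-(diethoxyphosphoryl)-3-methylbut-2-enoate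
Product: 27 ethyl (2E,4E,6R)-3,7-dimethyl-6-(3-methylbut-2-en-1-yl)-7-[(triethylsilyl)oxy]octa-2,4-dienoate, via lithiated phosphonate 26 (not isolated)
Conditions: 25, LiN(SiMe3)2, THF/DMPU, −78 °C; then 24, −78 to 0 °C
Reagents that add atoms: lithium bis(trimethylsilyl)amide [Li]N([Si](C)(C)C)[Si](C)(C)C (Li of 26)
Why: Vinylogous Horner–Wadsworth–Emmons olefination forms the new disubstituted alkene with E geometry, and the α-centre, flanked by a quaternary carbon, is not enolised at low temperature (descriptor R again by priority).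

Step 19
Reactants: 27 C15 dienoate
Product: 28 (2E,4E,6R)-3,7-dimethyl-6-(3-methylbut-2-en-1-yl)-7-[(triethylsilyl)oxy]octa-2,4-dien-1-ol
Conditions: i-Bu2AlH (2.2 equiv), CH2Cl2, −78 °C; aq. potassium sodium tartrate
Reagents that add atoms: none
Why: Hydride 1,2-reduction of the conjugated ester to the allylic alcohol leaves the alkenes and the silyl ether untouched.

Step 20
Reactants: 28 C15 dienol
Product: 29 (2E,4E,6R)-3,7-dimethyl-6-(3-methylbut-2-en-1-yl)-7-[(triethylsilyl)oxy]octa-2,4-dienal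
Conditions: MnO2, CH2Cl2, rt
Reagents that add atoms: none
Why: MnO2 oxidises the allylic alcohol selectively to the dienal without isomerising the double bonds.

Step 21
Reactants: 29 C15 dienal; 25 ethyl (2E)-4-(diethoxyphosphoryl)-3-methylbut-2-enoate
Product: 31 ethyl (2E,4E,6E,8E,10R)-3,7,11-trimethyl-10-(3-methylbut-2-en-1-yl)-11-[(triethylsilyl)oxy]dodeca-2,4,6,8-tetraenoate, via sodium phosphonate anion 30 (not isolated)
Conditions: 25, NaN(SiMe3)2, THF, −78 °C; then 29, −78 to 0 °C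
Reagents that add atoms: sodium bis(trimethylsilyl)amide [Na]N([Si](C)(C)C)[Si](C)(C)C (Na of 30)
Why: A second vinylogous Horner–Wadsworth–Emmons olefination, here through the sodium phosphonate anion because dienal 29 has no enolisable α-centre and needs no lithium/DMPU protocol, extends the chain by the next C5 unit with E selectivity at the new bond.

Step 22
Reactants: 31 C20 tetraenoate
Product: 32 (2E,4E,6E,8E,10R)-3,7,11-trimethyl-10-(3-methylbut-2-en-1-yl)-11-[(triethylsilyl)oxy]dodeca-2,4,6,8-tetraen-1-ol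
Conditions: i-Bu2AlH (2.2 equiv), CH2Cl2, −78 °C; aq. potassium sodium tartrate
Reagents that add atoms: none
Why: Hydride 1,2-reduction of the conjugated ester gives the polyenyl alcohol needed for salt formation.

Step 23
Reactants: 32 C20 tetraenol
Product: 33 [(2E,4E,6E,8E,10R)-3,7,11-trimethyl-10-(3-methylbut-2-en-1-yl)-11-[(triethylsilyl)oxy]dodeca-2,4,6,8-tetraen-1-yl](triphenyl)phosphonium bromide
Conditions: PPh3·HBr (1.05 equiv), CH2Cl2, 0 °C
Reagents that add atoms: triphenylphosphine hydrobromide [Br-].c1ccc(cc1)[PH+](c1ccccc1)c1ccccc1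
Why: The polyenylic alcohol ionises and PPh3 traps the cation at the primary terminus, as in retinyl phosphonium salt formation, while the tertiary silyl ether survives the brief, nearly stoichiometric acid exposure.

Step 24
Reactants: 18 cyclic C20 phosphonium bromide; 34 (2E,4E,6E)-2,7-dimethylocta-2,4,6-trienedial
Product: 35 (2E,4E,6E,8E,10E,12E)-13-[(1R,5S)-5-[(2E)-4-{[tert-butyl(diphenyl)silyl]oxy}-3-methylbut-2-en-1-yl]-2,6,6-trimethylcyclohex-2-en-1-yl]-2,7,11-trimethyltrideca-2,4,6,8,10,12-hexaenal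
Conditions: 34 (3 equiv), NaOMe, MeOH/CH2Cl2, 0 °C to rt; then n-heptane, reflux
Reagents that add atoms: none
Why: Wittig olefination of the allylic ylide with excess dialdehyde stops at mono-condensation, and the new disubstituted C11=C12 bond is equilibrated thermally to E as is routine for apo-carotenals.

Step 25
Reactants: 35 C30 aldehyde; 33 acyclic C20 phosphonium bromide
Product: 36 all-E (2S,6R,2'R)-2-[(2E)-4-{[tert-butyl(diphenyl)silyl]oxy}-3-methylbut-2-en-1-yl]-2'-(3-methylbut-2-en-1-yl)-1'-[(triethylsilyl)oxy]-3',4'-didehydro-1',2'-dihydro-ε,ψ-carotene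
Conditions: NaOMe, MeOH/CH2Cl2, rt; then n-heptane, reflux under N2, crystallisation
Reagents that add atoms: none
Why: The second Wittig olefination closes the C11'=C12' bond, and thermal Z to E isomerisation of this disubstituted bond gives the all-E C50 polyene without touching the three sp3 stereocentres.

Step 26
Reactants: 36 C50 bis-silyl ether
Product: 37 all-E (2S,6R,2'R)-2-[(2E)-4-hydroxy-3-methylbut-2-en-1-yl]-2'-(3-methylbut-2-en-1-yl)-3',4'-didehydro-1',2'-dihydro-ε,ψ-caroten-1'-ol (CNP0409952.2)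
Conditions: n-Bu4NF (4 equiv), THF, 0 °C to rt
Reagents that add atoms: none
Why: Fluoride-mediated desilylation removes the primary TBDPS and tertiary triethylsilyl ethers under non-acidic conditions that the polyene tolerates.

**Compound list**
1 | 2,4,4-trimethylcyclohex-2-en-1-one | CC1=CC(C)(C)CCC1=O | starting material
2 | 2,4,4-trimethylcyclohexa-2,5-dien-1-one | CC1=CC(C)(C)C=CC1=O | intermediate
3 | trimethyl{[(3R)-4,4,6-trimethyl-3-(prop-2-en-1-yl)cyclohexa-1,5-dien-1-yl]oxy}silane | C[Si](C)(C)OC1=C[C@@H](CC=C)C(C)(C)C=C1C | intermediate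
4 | (5R)-2,4,4-trimethyl-5-(prop-2-en-1-yl)cyclohex-2-en-1-one | O=C1C[C@@H](CC=C)C(C)(C)C=C1C | intermediate
5 | (2E)-2-methyl-4-[(1R)-2,2,4-trimethyl-5-oxocyclohex-3-en-1-yl]but-2-enal | O=C1C[C@@H](C/C=C(\C)C=O)C(C)(C)C=C1C | intermediate
6 | (5R)-5-[(2E)-4-hydroxy-3-methylbut-2-en-1-yl]-2,4,4-trimethylcyclohex-2-en-1-one | O=C1C[C@@H](C/C=C(\C)CO)C(C)(C)C=C1C | intermediate
7 | (5R)-5-[(2E)-4-{[tert-butyl(diphenyl)silyl]oxy}-3-methylbut-2-en-1-yl]-2,4,4-trimethylcyclohex-2-en-1-one | O=C1C[C@@H](C/C=C(\C)CO[Si](c2ccccc2)(c2ccccc2)C(C)(C)C)C(C)(C)C=C1C | intermediate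
8 | (2E)-3-methylpent-2-en-4-yn-1-ol | C#C/C(C)=C/CO | starting material
9 | tert-butyl(dimethyl){[(2E)-3-methylpent-2-en-4-yn-1-yl]oxy}silane | C#C/C(C)=C/CO[Si](C)(C)C(C)(C)C | intermediate
10 | [(1E,3E)-5-{[tert-butyl(dimethyl)silyl]oxy}-3-methylpenta-1,3-dien-1-yl](chloro)bis(cyclopentadienyl)zirconium | Cl[Zr](/C=C/C(C)=C/CO[Si](C)(C)C(C)(C)C)(C1C=CC=C1)C1C=CC=C1 | intermediate
11 | tert-butyl{[(2E,4E)-5-iodo-3-methylpenta-2,4-dien-1-yl]oxy}dimethylsilane | I/C=C/C(C)=C/CO[Si](C)(C)C(C)(C)C | intermediate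
12 | [(1E,3E)-5-{[tert-butyl(dimethyl)silyl]oxy}-3-methylpenta-1,3-dien-1-yl]magnesium chloride | Cl[Mg]/C=C/C(C)=C/CO[Si](C)(C)C(C)(C)C | intermediate
13 | {[(3S,5R)-3-[(1E,3E)-5-{[tert-butyl(dimethyl)silyl]oxy}-3-methylpenta-1,3-dien-1-yl]-5-[(2E)-4-{[tert-butyl(diphenyl)silyl]oxy}-3-methylbut-2-en-1-yl]-2,4,4-trimethylcyclohex-1-en-1-yl]oxy}trimethylsilane | CC(C)(C)[Si](C)(C)OC/C=C(C)/C=C/[C@@H]1C(C)=C(O[Si](C)(C)C)C[C@@H](C/C=C(\C)CO[Si](c2ccccc2)(c2ccccc2)C(C)(C)C)C1(C)C | intermediate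
14 | lithium (3S,5R)-3-[(1E,3E)-5-{[tert-butyl(dimethyl)silyl]oxy}-3-methylpenta-1,3-dien-1-yl]-5-[(2E)-4-{[tert-butyl(diphenyl)silyl]oxy}-3-methylbut-2-en-1-yl]-2,4,4-trimethylcyclohex-1-en-1-olate | [Li+].CC(C)(C)[Si](C)(C)OC/C=C(C)/C=C/[C@@H]1C(C)=C([O-])C[C@@H](C/C=C(\C)CO[Si](c2ccccc2)(c2ccccc2)C(C)(C)C)C1(C)C | intermediate
15 | (3S,5R)-3-[(1E,3E)-5-{[tert-butyl(dimethyl)silyl]oxy}-3-methylpenta-1,3-dien-1-yl]-5-[(2E)-4-{[tert-butyl(diphenyl)silyl]oxy}-3-methylbut-2-en-1-yl]-2,4,4-trimethylcyclohex-1-en-1-yl trifluoromethanesulfonate | CC(C)(C)[Si](C)(C)OC/C=C(C)/C=C/[C@@H]1C(C)=C(OS(=O)(=O)C(F)(F)F)C[C@@H](C/C=C(\C)CO[Si](c2ccccc2)(c2ccccc2)C(C)(C)C)C1(C)C | intermediate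
16 | tert-butyl{[(2E,4E)-5-[(1R,5S)-5-[(2E)-4-{[tert-butyl(diphenyl)silyl]oxy}-3-methylbut-2-en-1-yl]-2,6,6-trimethylcyclohex-2-en-1-yl]-3-methylpenta-2,4-dien-1-yl]oxy}dimethylsilane | CC(C)(C)[Si](C)(C)OC/C=C(C)/C=C/[C@@H]1C(C)=CC[C@@H](C/C=C(\C)CO[Si](c2ccccc2)(c2ccccc2)C(C)(C)C)C1(C)C | intermediate
17 | (2E,4E)-5-[(1R,5S)-5-[(2E)-4-{[tert-butyl(diphenyl)silyl]oxy}-3-methylbut-2-en-1-yl]-2,6,6-trimethylcyclohex-2-en-1-yl]-3-methylpenta-2,4-dien-1-ol | OC/C=C(C)/C=C/[C@@H]1C(C)=CC[C@@H](C/C=C(\C)CO[Si](c2ccccc2)(c2ccccc2)C(C)(C)C)C1(C)C | intermediate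
18 | {(2E,4E)-5-[(1R,5S)-5-[(2E)-4-{[tert-butyl(diphenyl)silyl]oxy}-3-methylbut-2-en-1-yl]-2,6,6-trimethylcyclohex-2-en-1-yl]-3-methylpenta-2,4-dien-1-yl}(triphenyl)phosphonium bromide | [Br-].c1ccc(cc1)[P+](c1ccccc1)(c1ccccc1)C/C=C(C)/C=C/[C@@H]1C(C)=CC[C@@H](C/C=C(\C)CO[Si](c2ccccc2)(c2ccccc2)C(C)(C)C)C1(C)C | intermediate
19 | 3-methylbut-2-en-1-ol | CC(C)=CCO | starting material
20 | [(2S)-3,3-dimethyloxiran-2-yl]methanol | OC[C@@H]1OC1(C)C | intermediate
21 | (2R)-3-methyl-2-(prop-2-en-1-yl)butane-1,3-diol | C=CC[C@H](CO)C(C)(C)O | intermediate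
22 | (2R)-3-methyl-2-(3-methylbut-2-en-1-yl)butane-1,3-diol | CC(C)=CC[C@H](CO)C(C)(C)O | intermediate
23 | (2S)-2-(2-hydroxypropan-2-yl)-5-methylhex-4-enal | CC(C)=CC[C@H](C=O)C(C)(C)O | intermediate
24 | (2S)-5-methyl-2-{2-[(triethylsilyl)oxy]propan-2-yl}hex-4-enal | CC(C)=CC[C@H](C=O)C(C)(C)O[Si](CC)(CC)CC | intermediate
25 | ethyl (2E)-4-(diethoxyphosphoryl)-3-methylbut-2-enoate | CCOC(=O)/C=C(\C)CP(=O)(OCC)OCC | starting material
26 | lithium (2E)-1-(diethoxyphosphoryl)-4-ethoxy-2-methyl-4-oxobut-2-en-1-ide | [Li+].CCOC(=O)/C=C(\C)[CH-]P(=O)(OCC)OCC | intermediate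
27 | ethyl (2E,4E,6R)-3,7-dimethyl-6-(3-methylbut-2-en-1-yl)-7-[(triethylsilyl)oxy]octa-2,4-dienoate | CC(C)=CC[C@H](/C=C/C(C)=C/C(=O)OCC)C(C)(C)O[Si](CC)(CC)CC | intermediate
28 | (2E,4E,6R)-3,7-dimethyl-6-(3-methylbut-2-en-1-yl)-7-[(triethylsilyl)oxy]octa-2,4-dien-1-ol | CC(C)=CC[C@H](/C=C/C(C)=C/CO)C(C)(C)O[Si](CC)(CC)CC | intermediate
29 | (2E,4E,6R)-3,7-dimethyl-6-(3-methylbut-2-en-1-yl)-7-[(triethylsilyl)oxy]octa-2,4-dienal | CC(C)=CC[C@H](/C=C/C(C)=C/C=O)C(C)(C)O[Si](CC)(CC)CC | intermediate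
30 | sodium (2E)-1-(diethoxyphosphoryl)-4-ethoxy-2-methyl-4-oxobut-2-en-1-ide | [Na+].CCOC(=O)/C=C(\C)[CH-]P(=O)(OCC)OCC | intermediate
31 | ethyl (2E,4E,6E,8E,10R)-3,7,11-trimethyl-10-(3-methylbut-2-en-1-yl)-11-[(triethylsilyl)oxy]dodeca-2,4,6,8-tetraenoate | CC(C)=CC[C@H](/C=C/C(C)=C/C=C/C(C)=C/C(=O)OCC)C(C)(C)O[Si](CC)(CC)CC | intermediate
32 | (2E,4E,6E,8E,10R)-3,7,11-trimethyl-10-(3-methylbut-2-en-1-yl)-11-[(triethylsilyl)oxy]dodeca-2,4,6,8-tetraen-1-ol | CC(C)=CC[C@H](/C=C/C(C)=C/C=C/C(C)=C/CO)C(C)(C)O[Si](CC)(CC)CC | intermediate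
33 | [(2E,4E,6E,8E,10R)-3,7,11-trimethyl-10-(3-methylbut-2-en-1-yl)-11-[(triethylsilyl)oxy]dodeca-2,4,6,8-tetraen-1-yl](triphenyl)phosphonium bromide | [Br-].CC(C)=CC[C@H](/C=C/C(C)=C/C=C/C(C)=C/C[P+](c1ccccc1)(c1ccccc1)c1ccccc1)C(C)(C)O[Si](CC)(CC)CC | intermediate
34 | (2E,4E,6E)-2,7-dimethylocta-2,4,6-trienedial | O=C/C(C)=C/C=C/C=C(C)/C=O | starting material
35 | (2E,4E,6E,8E,10E,12E)-13-[(1R,5S)-5-[(2E)-4-{[tert-butyl(diphenyl)silyl]oxy}-3-methylbut-2-en-1-yl]-2,6,6-trimethylcyclohex-2-en-1-yl]-2,7,11-trimethyltrideca-2,4,6,8,10,12-hexaenal | O=C/C(C)=C/C=C/C=C(C)/C=C/C=C(C)/C=C/[C@@H]1C(C)=CC[C@@H](C/C=C(\C)CO[Si](c2ccccc2)(c2ccccc2)C(C)(C)C)C1(C)C | intermediate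
36 | all-E (2S,6R,2'R)-2-[(2E)-4-{[tert-butyl(diphenyl)silyl]oxy}-3-methylbut-2-en-1-yl]-2'-(3-methylbut-2-en-1-yl)-1'-[(triethylsilyl)oxy]-3',4'-didehydro-1',2'-dihydro-ε,ψ-carotene | CC(C)=CC[C@H](/C=C/C(C)=C/C=C/C(C)=C/C=C/C(C)=C/C=C/C=C(C)/C=C/C=C(C)/C=C/[C@@H]1C(C)=CC[C@@H](C/C=C(\C)CO[Si](c2ccccc2)(c2ccccc2)C(C)(C)C)C1(C)C)C(C)(C)O[Si](CC)(CC)CC | intermediate
37 | all-E (2S,6R,2'R)-2-[(2E)-4-hydroxy-3-methylbut-2-en-1-yl]-2'-(3-methylbut-2-en-1-yl)-3',4'-didehydro-1',2'-dihydro-ε,ψ-caroten-1'-ol (CNP0409952.2) | CC(C)=CC[C@H](/C=C/C(C)=C/C=C/C(C)=C/C=C/C(C)=C/C=C/C=C(C)/C=C/C=C(C)/C=C/[C@@H]1C(C)=CC[C@@H](C/C=C(\C)CO)C1(C)C)C(C)(C)O | target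

**Step count and risks**

Total steps: 26. Longest linear sequence: 13 steps (ring branch: steps 1–5, 8–12, 24–26; the acyclic branch, steps 13–23, 25, 26, is equally long).

Three steps most likely to fail:

Step 2 (the proposed new reaction): enantioselectivity, C5 versus C3 regioselectivity and turnover of the silylium/IDPi cycle on a cross-conjugated dienone are unproven. The fallback uses known chemistry, sets out from 2 and comes back at 4. TiCl4-mediated Hosomi–Sakurai conjugate allylation of 2 (allylSiMe3, TiCl4, CH2Cl2, −78 °C) gives rac-2,4,4-trimethyl-5-(prop-2-en-1-yl)cyclohex-2-en-1-one F1. Luche reduction (NaBH4, CeCl3·7H2O, MeOH) then gives the cis alcohol rac-(1S,5R)-2,4,4-trimethyl-5-(prop-2-en-1-yl)cyclohex-2-en-1-ol F2 by axial hydride delivery, as with carvone. Kinetic resolution with Candida antarctica lipase B and vinyl acetate, run past half conversion, should acetylate the (1R)-carbinol (Kazlauskas rule) to (1R,5S)-2,4,4-trimethyl-5-(prop-2-en-1-yl)cyclohex-2-en-1-yl acetate F3 and leave (1S,5R)-2,4,4-trimethyl-5-(prop-2-en-1-yl)cyclohex-2-en-1-ol F4, which MnO2 oxidises to 4.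

Step 8: the enone carries an α-methyl group and its β-carbon is next to a quaternary centre, so the conjugate addition may stall or divert to 1,2-addition. The fallback sets out from 7 and comes back at 16. Luche reduction of 7 gives (1S,5R)-5-[(2E)-4-{[tert-butyl(diphenyl)silyl]oxy}-3-methylbut-2-en-1-yl]-2,4,4-trimethylcyclohex-2-en-1-ol F5, in which the hydroxyl is cis to the side chain. Esterification with picolinic acid (EDC·HCl, DMAP) gives (1S,5R)-5-[(2E)-4-{[tert-butyl(diphenyl)silyl]oxy}-3-methylbut-2-en-1-yl]-2,4,4-trimethylcyclohex-2-en-1-yl pyridine-2-carboxylate F6. Picolinate-directed copper-mediated allylic substitution with Grignard reagent 12 (CuBr·SMe2, THF, −40 °C) then attacks the γ-carbon anti to the leaving group (anti-SN2'), which forms the C6–C7 bond trans to the side chain and shifts the alkene to C4=C5 in one operation. This gives 16 directly, so steps 9 and 10 fall away.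

Step 14: the magnesium alkoxide of 20 could undergo Payne rearrangement and divert attack to C1, or the Lewis-acidic magnesium salts could open the epoxide at the tertiary carbon. The fallback sets out from 20 and comes back at 21. Silylation (t-BuMe2SiCl, imidazole) gives tert-butyl{[(2S)-3,3-dimethyloxiran-2-yl]methoxy}dimethylsilane F7, which has no free alkoxide and therefore cannot rearrange. Copper-catalysed opening with allylMgCl at C2 with inversion gives (3R)-3-({[tert-butyl(dimethyl)silyl]oxy}methyl)-2-methylhex-5-en-2-ol F8, and n-Bu4NF releases 21.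

Further compounds
F1 | step 2 | rac-2,4,4-trimethyl-5-(prop-2-en-1-yl)cyclohex-2-en-1-one (racemate) | C=CCC1CC(=O)C(C)=CC1(C)C
F2 | step 2 | rac-(1S,5R)-2,4,4-trimethyl-5-(prop-2-en-1-yl)cyclohex-2-en-1-ol (racemate, one enantiomer drawn) | O[C@H]1C[C@@H](CC=C)C(C)(C)C=C1C
F3 | step 2 | (1R,5S)-2,4,4-trimethyl-5-(prop-2-en-1-yl)cyclohex-2-en-1-yl acetate | CC(=O)O[C@@H]1C[C@H](CC=C)C(C)(C)C=C1C
F4 | step 2 | (1S,5R)-2,4,4-trimethyl-5-(prop-2-en-1-yl)cyclohex-2-en-1-ol | O[C@H]1C[C@@H](CC=C)C(C)(C)C=C1C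
F5 | step 8 | (1S,5R)-5-[(2E)-4-{[tert-butyl(diphenyl)silyl]oxy}-3-methylbut-2-en-1-yl]-2,4,4-trimethylcyclohex-2-en-1-ol | O[C@H]1C[C@@H](C/C=C(\C)CO[Si](c2ccccc2)(c2ccccc2)C(C)(C)C)C(C)(C)C=C1C
F6 | step 8 | (1S,5R)-5-[(2E)-4-{[tert-butyl(diphenyl)silyl]oxy}-3-methylbut-2-en-1-yl]-2,4,4-trimethylcyclohex-2-en-1-yl pyridine-2-carboxylate | O=C(O[C@H]1C[C@@H](C/C=C(\C)CO[Si](c2ccccc2)(c2ccccc2)C(C)(C)C)C(C)(C)C=C1C)c1ccccn1
F7 | step 14 | tert-butyl{[(2S)-3,3-dimethyloxiran-2-yl]methoxy}dimethylsilane | CC(C)(C)[Si](C)(C)OC[C@@H]1OC1(C)C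
F8 | step 14 | (3R)-3-({[tert-butyl(dimethyl)silyl]oxy}methyl)-2-methylhex-5-en-2-ol | C=CC[C@H](CO[Si](C)(C)C(C)(C)C)C(C)(C)O
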